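The readings were generated by integration with constants of no real substance; noise was put on by code.

Decide to hold one thing still, the share of the substrate lost per minute, and stretch the alder run of 30.0 min out to 2.5 h.

in all of them: substrate 0.050 M; free catalyst 0.25 mM
- alder: coupling partner 0.11 M; run made earlier
- flask: coupling partner 0.0750 M; time 2.5 h

alder run (percent of the substrate charged)

| time / min | target / % | substrate / % | over-reaction product / % |
|---|---|---|---|
| 2.50 | 0.4 | 98.1 | 0 |
| 8.00 | 1.3 | 96.8 | 0.1 |
| 15.0 | 5.8 | 94.5 | 0.1 |
| 20.0 | 6.7 | 93.1 | 0.9 |
| 30.0 | 9.5 | 91.9 | 1.5 |

(each reading ± 1 percentage point)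

- how much target the flask holds at 2.5 h, in percent of the substrate charged
- how much substrate the flask holds at 2.5 h, in percent of the substrate charged
- how much over-reaction product the flask holds at 2.5 h, in percent of the substrate charged



Try a straight line first: the alder run lost 8.10% of its substrate in 30.0 min, and that pace kept up for 2.5 h leaves 59.5%. But substrate thins as it goes, so a fixed pace presses too hard. Freeze instead the fraction of the remaining substrate that goes per minute, the loss constant 0.00312 min⁻¹ (a pseudo-first-order constant), pooled from the last two readings, where the loss stands clear of the scatter. That leaves 62.6% substrate.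

Now the objection: this flask has 0.0750 M coupling partner against 0.11 M. First order in partner would scale the constant by 0.682 and leave 72.7%. The alder run has a single partner charge, so it does not separate these; make a bet: guess that the catalyst already holds its partner at both charges, and keep the constant unscaled.

For the split, treat the alder target curve as a line, so the area under it is half of final height times time. Over-reaction product over that area gives a second constant, 0.0105 min⁻¹, a shaky one, as its reading of 1.5% sits close to the scatter. Two first-order steps in a row then give 17.7% target and 19.7% over-reaction product.

The forecast says 73% substrate, 17% target and 9% over-reaction product, with the words “I assume first order in partner”; my reckoning parts from it on that bet.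

The flask gives 62.2% substrate, 20.4% target and 17.3% over-reaction product.

    coupling partner + free catalyst ⇌ catalyst intermediate A (K = 900 M⁻¹, k = 1.10 M⁻¹ s⁻¹)
    catalyst intermediate C → catalyst intermediate D (k = 0.120 s⁻¹)
    catalyst intermediate D → free catalyst + target (k = 0.120 s⁻¹)
    substrate + catalyst intermediate B ⇌ catalyst intermediate C (K = 5.30 M⁻¹, k = 0.710 M⁻¹ s⁻¹)
    target → over-reaction product (k = 1.40 × 10⁻⁴ s⁻¹)
    catalyst intermediate A → catalyst intermediate B (k = 1.70 s⁻¹)
    catalyst intermediate D → spent catalyst (k = 2.30 × 10⁻⁴ s⁻¹)
    2 catalyst intermediate D ⇌ resting dimer, settled at all times (K = 12000 M⁻¹)

The loss constant gives substrate a half-life of 3.70 h, longer than the 1.4 h half-life of target by its conversion into over-reaction product alone, and in this flask target reads 20.4% at 2.5 h and 20.0% at 4.0 h, while over-reaction product climbs to 32.8%. At that later reading the same flask holds 47.0% substrate, against 47.3% from the loss constant.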